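**Plan**

- Numbering: C7 is the benzylic carbinol carbon, C8 the aryloxy-bearing carbon, C9 the CH2OH carbon. Ring A is the 4-hydroxy-3,5-dimethoxyphenyl ring, ring B the 2,6-dimethoxy-4-(3-hydroxypropyl)phenoxy ring. The target is the threo (7R,8R) isomer.
- Retrosynthesis cuts, in order: the two O–benzyl bonds; C7–OH and the side-chain CH2–OH (both traced back to C–B bonds); the ring A C1–C7 bond; the C7–C8 bond (CHCl insertion); the C8–O(ring B) bond; the C8–C9 bond (CHBr insertion).
- Enabling feature: C7 is a secondary carbinol carbon flanked by ring A and the oxygenated C8. A C–OH is the oxidation product of a C–B bond, so C7 can be carried as a boron-bearing carbon with a chloride on it. Ring A then arrives on boron as a nucleophile and shifts to C7.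
- Forward: the chain grows C9 → C8 → C7 on boron by two Matteson homologations, with the ring B phenoxide entering at C8. The ring A Grignard reagent is joined at C7, one peroxide oxidation turns both C–B bonds (C7 and the hydroborated allyl terminus) into the two alcohols, and hydrogenolysis finishes.
- Stereochemistry: C8 and C7 both come from the single (S,S)-1,2-dicyclohexylethane-1,2-diol on boron. Each homologation gives the (αR)-halide, each substitution inverts, and the oxidation retains, which gives (7R,8R).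

Key step: step 6

Remark on the chemistry: C2-symmetric (R,R)-1,2-diol boronic esters are taken to give (αS)-α-halo boronic esters in the Matteson homologation, so the (S,S)-diol is used to obtain the (αR) series.

**Step 1**
Reactants: 1 potassium (benzyloxymethyl)trifluoroborate; 2 (1S,2S)-1,2-dicyclohexylethane-1,2-diol
Product: 3 (4S,5S)-2-[(benzyloxy)methyl]-4,5-dicyclohexyl-1,3,2-dioxaborolane
Conditions: Me3SiCl (3 equiv), MeCN, rt
Reagents that add atoms: none
Why: Silicon abstracts fluoride from the trifluoroborate and the freed boron is esterified by the diol (trifluoroborate-to-boronic ester exchange); no stereocentre is formed.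

**Step 2**
Reactants: 3 (4S,5S)-2-[(benzyloxy)methyl]-4,5-dicyclohexyl-1,3,2-dioxaborolane
Product: 5 (4S,5S)-2-[(1R)-2-(benzyloxy)-1-bromoethyl]-4,5-dicyclohexyl-1,3,2-dioxaborolane, via lithium dibromomethyl borate complex 4 (not isolated)
Conditions: CH2Br2, LiN(iPr)2 (LDA), THF, −78 °C; then ZnCl2, −78 °C → rt
Reagents that add atoms: dibromomethane, BrCBr
Why: Matteson homologation: LiCHBr2 adds to boron and ZnCl2 promotes the 1,2-shift of the benzyloxymethyl group with loss of one diastereotopic bromide, the C2-symmetric (S,S)-diol directing formation of the (1R)-bromide at the future C8.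

**Step 3**
Reactants: 5 (4S,5S)-2-[(1R)-2-(benzyloxy)-1-bromoethyl]-4,5-dicyclohexyl-1,3,2-dioxaborolane; 6 4-allyl-2,6-dimethoxyphenol
Product: 8 (4S,5S)-2-[(1S)-1-(4-allyl-2,6-dimethoxyphenoxy)-2-(benzyloxy)ethyl]-4,5-dicyclohexyl-1,3,2-dioxaborolane, via sodium 4-allyl-2,6-dimethoxyphenoxide 7 (not isolated)
Conditions: NaH, THF, 0 °C; then 5, THF/DMSO, 0 °C → rt
Reagents that add atoms: none
Why: Matteson substitution by an oxygen nucleophile: the phenoxide displaces the bromide α to boron with inversion (borate formation and 1,2-oxygen shift, or direct SN2), which sets C8; the high SN2 reactivity of α-boryl halides should offset the hindrance of the 2,6-dimethoxyphenoxide.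

**Step 4**
Reactants: 8 (4S,5S)-2-[(1S)-1-(4-allyl-2,6-dimethoxyphenoxy)-2-(benzyloxy)ethyl]-4,5-dicyclohexyl-1,3,2-dioxaborolane
Product: 10 (4S,5S)-2-[(1R,2R)-2-(4-allyl-2,6-dimethoxyphenoxy)-3-(benzyloxy)-1-chloropropyl]-4,5-dicyclohexyl-1,3,2-dioxaborolane, via lithium dichloromethyl borate complex 9 (not isolated)
Conditions: CH2Cl2, nBuLi, THF, −100 °C; then 8; then ZnCl2 (excess, to saturate the ether oxygens), −100 °C → rt
Reagents that add atoms: dichloromethane, ClCCl
Why: Second Matteson homologation: preformed LiCHCl2 adds to boron and the C8 carbon migrates with retention, the same (S,S)-diol directing the (1R)-chloride at C7; nBuLi is consumed before 8 is added, so the allyl group is not exposed to strong base.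

**Step 5**
Reactants: 11 4-bromo-2,6-dimethoxyphenol
Product: 12 2-(benzyloxy)-5-bromo-1,3-dimethoxybenzene
Conditions: BnBr, K2CO3, DMF, rt
Reagents that add atoms: benzyl bromide, BrCc1ccccc1
Why: Williamson ether synthesis masks the ring A phenol as a benzyl ether that survives Grignard formation and leaves in the last step together with the C9 benzyl ether.

**Step 6**
Reactants: 10 (4S,5S)-2-[(1R,2R)-2-(4-allyl-2,6-dimethoxyphenoxy)-3-(benzyloxy)-1-chloropropyl]-4,5-dicyclohexyl-1,3,2-dioxaborolane; 12 2-(benzyloxy)-5-bromo-1,3-dimethoxybenzene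
Product: 15 (4S,5S)-2-{(1R,2S)-2-(4-allyl-2,6-dimethoxyphenoxy)-3-(benzyloxy)-1-[4-(benzyloxy)-3,5-dimethoxyphenyl]propyl}-4,5-dicyclohexyl-1,3,2-dioxaborolane, via [4-(benzyloxy)-3,5-dimethoxyphenyl]magnesium bromide 13 (not isolated), via bromomagnesium aryl borate complex 14 (not isolated)
Conditions: 12, Mg, THF, rt → 40 °C; then 10, THF, −78 °C → rt, 16 h
Reagents that add atoms: none
Why: The Grignard reagent 13 adds to the trigonal boron of 10 to give the tetracoordinate borate 14, and on warming the ring A aryl group shifts from boron to C7 anti-periplanar to the C7–Cl bond while MgBrCl assists chloride departure (1,2-metallate rearrangement), which forms the aryl–C7 bond and leaves boron on C7 as the latent hydroxyl. The closest known reaction type is the Matteson substitution of α-chloro boronic esters, β-alkoxy-substituted ones included, by Grignard reagents; no ring is closed. The new C7 stereocentre is set by stereospecific inversion of the (1R)-chloride, whose configuration came from the (S,S)-diol on boron, so C7 is (1R) in 15 and C8 is untouched. The step needs the aryl shift with chloride loss to outrun β-elimination of the C8 aryloxide and migration of a ring oxygen; the far better α-leaving group, borate formation at low temperature and the high migratory aptitude of the electron-rich aryl group should secure this. Boron is the only electrophilic site of 10 toward 13, so the allyl group and the benzyl and methyl ethers are not touched.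

**Step 7**
Reactants: 15 (4S,5S)-2-{(1R,2S)-2-(4-allyl-2,6-dimethoxyphenoxy)-3-(benzyloxy)-1-[4-(benzyloxy)-3,5-dimethoxyphenyl]propyl}-4,5-dicyclohexyl-1,3,2-dioxaborolane
Product: 17 (1R,2R)-3-(benzyloxy)-1-[4-(benzyloxy)-3,5-dimethoxyphenyl]-2-[4-(3-hydroxypropyl)-2,6-dimethoxyphenoxy]propan-1-ol, via B-alkyl-9-BBN adduct 16 (not isolated)
Conditions: 9-BBN, THF, 0 °C → rt; then aq NaOH, 30% H2O2, 0 °C → rt
Reagents that add atoms: hydrogen peroxide, OO
Why: Brown hydroboration places boron on the terminal carbon of the allyl group, and alkaline peroxide then oxidises every C–B bond in one operation; the C7–B bond becomes C7–OH with retention, which gives (7R) and the threo relationship to C8.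

**Step 8**
Reactants: 17 (1R,2R)-3-(benzyloxy)-1-[4-(benzyloxy)-3,5-dimethoxyphenyl]-2-[4-(3-hydroxypropyl)-2,6-dimethoxyphenoxy]propan-1-ol
Product: 18 (1R,2R)-1-(4-hydroxy-3,5-dimethoxyphenyl)-2-[4-(3-hydroxypropyl)-2,6-dimethoxyphenoxy]propane-1,3-diol
Conditions: H2 (1 atm), 10% Pd/C, EtOAc, rt
Reagents that add atoms: none
Why: Catalytic hydrogenolysis cleaves the aryl and the alkyl benzyl ether; neutral, acid-free conditions should leave the benzylic C7–OH and its configuration intact.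

**Compound list**

1 | potassium (benzyloxymethyl)trifluoroborate | [K+].F[B-](F)(F)COCc1ccccc1 | starting material
2 | (1S,2S)-1,2-dicyclohexylethane-1,2-diol | O[C@@H](C1CCCCC1)[C@@H](O)C1CCCCC1 | starting material
3 | (4S,5S)-2-[(benzyloxy)methyl]-4,5-dicyclohexyl-1,3,2-dioxaborolane | c1ccccc1COCB1O[C@@H](C2CCCCC2)[C@H](C2CCCCC2)O1 | intermediate
4 | lithium dibromomethyl borate complex of 3 | [Li+].c1ccccc1COC[B-]1(C(Br)Br)O[C@@H](C2CCCCC2)[C@H](C2CCCCC2)O1 | intermediate (not isolated)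
5 | (4S,5S)-2-[(1R)-2-(benzyloxy)-1-bromoethyl]-4,5-dicyclohexyl-1,3,2-dioxaborolane | c1ccccc1COC[C@H](Br)B1O[C@@H](C2CCCCC2)[C@H](C2CCCCC2)O1 | intermediate
6 | 4-allyl-2,6-dimethoxyphenol | C=CCc1cc(OC)c(O)c(OC)c1 | starting material
7 | sodium 4-allyl-2,6-dimethoxyphenoxide | [Na+].[O-]c1c(OC)cc(CC=C)cc1OC | intermediate (not isolated)
8 | (4S,5S)-2-[(1S)-1-(4-allyl-2,6-dimethoxyphenoxy)-2-(benzyloxy)ethyl]-4,5-dicyclohexyl-1,3,2-dioxaborolane | c1ccccc1COC[C@@H](Oc1c(OC)cc(CC=C)cc1OC)B1O[C@@H](C2CCCCC2)[C@H](C2CCCCC2)O1 | intermediate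
9 | lithium dichloromethyl borate complex of 8 | [Li+].c1ccccc1COC[C@@H](Oc1c(OC)cc(CC=C)cc1OC)[B-]1(C(Cl)Cl)O[C@@H](C2CCCCC2)[C@H](C2CCCCC2)O1 | intermediate (not isolated)
10 | (4S,5S)-2-[(1R,2R)-2-(4-allyl-2,6-dimethoxyphenoxy)-3-(benzyloxy)-1-chloropropyl]-4,5-dicyclohexyl-1,3,2-dioxaborolane | c1ccccc1COC[C@@H](Oc1c(OC)cc(CC=C)cc1OC)[C@H](Cl)B1O[C@@H](C2CCCCC2)[C@H](C2CCCCC2)O1 | intermediate
11 | 4-bromo-2,6-dimethoxyphenol | COc1cc(Br)cc(OC)c1O | starting material
12 | 2-(benzyloxy)-5-bromo-1,3-dimethoxybenzene | COc1cc(Br)cc(OC)c1OCc1ccccc1 | intermediate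
13 | [4-(benzyloxy)-3,5-dimethoxyphenyl]magnesium bromide | COc1cc([Mg]Br)cc(OC)c1OCc1ccccc1 | intermediate (not isolated)
14 | bromomagnesium aryl borate complex of 10 | Br[Mg+].c1ccccc1COC[C@@H](Oc1c(OC)cc(CC=C)cc1OC)[C@H](Cl)[B-]1(c2cc(OC)c(OCc3ccccc3)c(OC)c2)O[C@@H](C2CCCCC2)[C@H](C2CCCCC2)O1 | intermediate (not isolated)
15 | (4S,5S)-2-{(1R,2S)-2-(4-allyl-2,6-dimethoxyphenoxy)-3-(benzyloxy)-1-[4-(benzyloxy)-3,5-dimethoxyphenyl]propyl}-4,5-dicyclohexyl-1,3,2-dioxaborolane | c1ccccc1COC[C@@H](Oc1c(OC)cc(CC=C)cc1OC)[C@@H](c1cc(OC)c(OCc2ccccc2)c(OC)c1)B1O[C@@H](C2CCCCC2)[C@H](C2CCCCC2)O1 | intermediate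
16 | B-alkyl-9-BBN adduct of 15 (9-borabicyclo[3.3.1]nonan-9-yl group on the terminal carbon of the former allyl group) | c1ccccc1COC[C@@H](Oc1c(OC)cc(CCCB2C3CCCC2CCC3)cc1OC)[C@@H](c1cc(OC)c(OCc2ccccc2)c(OC)c1)B1O[C@@H](C2CCCCC2)[C@H](C2CCCCC2)O1 | intermediate (not isolated)
17 | (1R,2R)-3-(benzyloxy)-1-[4-(benzyloxy)-3,5-dimethoxyphenyl]-2-[4-(3-hydroxypropyl)-2,6-dimethoxyphenoxy]propan-1-ol | c1ccccc1COC[C@@H](Oc1c(OC)cc(CCCO)cc1OC)[C@@H](c1cc(OC)c(OCc2ccccc2)c(OC)c1)O | intermediate
18 | (1R,2R)-1-(4-hydroxy-3,5-dimethoxyphenyl)-2-[4-(3-hydroxypropyl)-2,6-dimethoxyphenoxy]propane-1,3-diol | COc1cc([C@@H](O)[C@@H](CO)Oc2c(OC)cc(CCCO)cc2OC)cc(OC)c1O | target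

**Totals**

Total step count: 8. Longest linear sequence: 7 (steps 1, 2, 3, 4, 6, 7, 8).

**Steps most likely to fail**

Step 6. In borate 14 the C8 aryloxide may be expelled by β-elimination faster than the aryl group shifts, or a slow shift at the hindered boron may allow chloride exchange to erode the C7 configuration. The fallback sets out from 10 and comes back at 17. Hydroboration of the allyl group of 10 with 9-BBN (THF, rt) would give the B-alkyl-9-BBN adduct of 10 F1, which is not isolated. Buffered oxidation (30% H2O2, pH 8 sodium phosphate buffer, 0 °C) would convert the side-chain borane into the alcohol and collapse the α-chloro boronic ester to the aldehyde, giving (2R)-3-(benzyloxy)-2-[4-(3-hydroxypropyl)-2,6-dimethoxyphenoxy]propanal F2. Cram-chelate-controlled addition of Grignard reagent 13 (excess, MgBr2·OEt2, CH2Cl2/THF, −78 °C) should then give the threo alcohol 17. Magnesium is held between the aldehyde oxygen and the C8 aryloxy and ortho-methoxy oxygens, and attack comes from the face opposite the CH2OBn group.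

Step 3. The doubly ortho-substituted phenoxide may substitute too slowly, so that bromide exchange epimerises the C8 centre or elimination takes over. The fallback sets out from 6 and comes back at 17, taking C8 from the chiral pool instead of from boron. Mitsunobu reaction of 6 with methyl (2S)-3-(benzyloxy)-2-hydroxypropanoate (PPh3, DIAD, THF, 0 °C → rt, inversion) would give methyl (2R)-2-(4-allyl-2,6-dimethoxyphenoxy)-3-(benzyloxy)propanoate F3. Reduction with iBu2AlH (CH2Cl2, −78 °C) would give (2R)-2-(4-allyl-2,6-dimethoxyphenoxy)-3-(benzyloxy)propanal F4. Chelation-controlled addition of 13 (MgBr2·OEt2, CH2Cl2/THF, −78 °C) should give (1R,2R)-2-(4-allyl-2,6-dimethoxyphenoxy)-3-(benzyloxy)-1-[4-(benzyloxy)-3,5-dimethoxyphenyl]propan-1-ol F5. Hydroboration with 9-BBN would give the 9-BBN adduct of F5 F6, not isolated, and aq NaOH/H2O2 would then give 17.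

Step 8. Hydrogenolysis may also cleave the benzylic C7–O bond, or C7 may lose its configuration through a quinone methide once the para phenol of ring A is free. The fallback sets out from 15 and comes back at 18, keeping boron on C7 through the hydrogenolysis. Hydroboration of the allyl group of 15 with pinacolborane ([Ir(cod)Cl]2, bis(diphenylphosphino)methane, CH2Cl2, rt) would give (4S,5S)-2-[(1R,2S)-3-(benzyloxy)-1-[4-(benzyloxy)-3,5-dimethoxyphenyl]-2-{2,6-dimethoxy-4-[3-(4,4,5,5-tetramethyl-1,3,2-dioxaborolan-2-yl)propyl]phenoxy}propyl]-4,5-dicyclohexyl-1,3,2-dioxaborolane F7. Hydrogenolysis (H2, 10% Pd/C, EtOAc), with no benzylic C–O bond present, would give 4-[(1R,2S)-1-[(4S,5S)-4,5-dicyclohexyl-1,3,2-dioxaborolan-2-yl]-2-{2,6-dimethoxy-4-[3-(4,4,5,5-tetramethyl-1,3,2-dioxaborolan-2-yl)propyl]phenoxy}-3-hydroxypropyl]-2,6-dimethoxyphenol F8. Mild oxidation of both C–B bonds (NaBO3·4H2O, THF/H2O, rt) should then give 18 with retention at C7.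

Further compounds
F1 | step 6 | 9-BBN adduct of 10: (4S,5S)-2-[(1R,2R)-3-(benzyloxy)-2-{4-[3-(9-borabicyclo[3.3.1]nonan-9-yl)propyl]-2,6-dimethoxyphenoxy}-1-chloropropyl]-4,5-dicyclohexyl-1,3,2-dioxaborolane | c1ccccc1COC[C@@H](Oc1c(OC)cc(CCCB2C3CCCC2CCC3)cc1OC)[C@H](Cl)B1O[C@@H](C2CCCCC2)[C@H](C2CCCCC2)O1
F2 | step 6 | (2R)-3-(benzyloxy)-2-[4-(3-hydroxypropyl)-2,6-dimethoxyphenoxy]propanal | c1ccccc1COC[C@@H](Oc1c(OC)cc(CCCO)cc1OC)C=O
F3 | step 3 | methyl (2R)-2-(4-allyl-2,6-dimethoxyphenoxy)-3-(benzyloxy)propanoate | c1ccccc1COC[C@@H](Oc1c(OC)cc(CC=C)cc1OC)C(=O)OC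
F4 | step 3 | (2R)-2-(4-allyl-2,6-dimethoxyphenoxy)-3-(benzyloxy)propanal | c1ccccc1COC[C@@H](Oc1c(OC)cc(CC=C)cc1OC)C=O
F5 | step 3 | (1R,2R)-2-(4-allyl-2,6-dimethoxyphenoxy)-3-(benzyloxy)-1-[4-(benzyloxy)-3,5-dimethoxyphenyl]propan-1-ol | c1ccccc1COC[C@@H](Oc1c(OC)cc(CC=C)cc1OC)[C@@H](c1cc(OC)c(OCc2ccccc2)c(OC)c1)O
F6 | step 3 | 9-BBN adduct of F5: (1R,2R)-3-(benzyloxy)-1-[4-(benzyloxy)-3,5-dimethoxyphenyl]-2-{4-[3-(9-borabicyclo[3.3.1]nonan-9-yl)propyl]-2,6-dimethoxyphenoxy}propan-1-ol | c1ccccc1COC[C@@H](Oc1c(OC)cc(CCCB2C3CCCC2CCC3)cc1OC)[C@@H](c1cc(OC)c(OCc2ccccc2)c(OC)c1)O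
F7 | step 8 | (4S,5S)-2-[(1R,2S)-3-(benzyloxy)-1-[4-(benzyloxy)-3,5-dimethoxyphenyl]-2-{2,6-dimethoxy-4-[3-(4,4,5,5-tetramethyl-1,3,2-dioxaborolan-2-yl)propyl]phenoxy}propyl]-4,5-dicyclohexyl-1,3,2-dioxaborolane | c1ccccc1COC[C@@H](Oc1c(OC)cc(CCCB2OC(C)(C)C(C)(C)O2)cc1OC)[C@@H](c1cc(OC)c(OCc2ccccc2)c(OC)c1)B1O[C@@H](C2CCCCC2)[C@H](C2CCCCC2)O1
F8 | step 8 | 4-[(1R,2S)-1-[(4S,5S)-4,5-dicyclohexyl-1,3,2-dioxaborolan-2-yl]-2-{2,6-dimethoxy-4-[3-(4,4,5,5-tetramethyl-1,3,2-dioxaborolan-2-yl)propyl]phenoxy}-3-hydroxypropyl]-2,6-dimethoxyphenol | OC[C@@H](Oc1c(OC)cc(CCCB2OC(C)(C)C(C)(C)O2)cc1OC)[C@@H](c1cc(OC)c(O)c(OC)c1)B1O[C@@H](C2CCCCC2)[C@H](C2CCCCC2)O1
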